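The 18-membered ring is opened at the bond between C1 of ring C (the phenol ring, with its oxygen at C4 and the ether oxygen to ring D at C5) and the benzylic carbon of the ethano bridge to ring B. An intramolecular Friedel–Crafts acylation by the ring B arylacetic acid exploits the fact that C1 is unsubstituted and para to the C4 alkoxy oxygen. One operation therefore forms the last skeletal bond and the macrocycle, leaving a ketone that is removed afterwards. The precursor is an open-chain tetra-aryl acid: two diaryl ethers (B–O–A and D–O–C), a saturated two-carbon bridge between rings D and A, and the ring C oxygen masked as an isopropyl ether.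

Key step: step 8

Remark: ring A is the methoxy-bearing 1,2,3-trisubstituted ring, ring B the meta-linked ring, ring C the phenol ring (C1 bridge carbon, C4 hydroxyl or isopropoxy oxygen, C5 ether oxygen to ring D) and ring D the para-linked ring. The target has no stereocentre. Compounds 1, 2, 7 and 8 are assumed to be purchasable.

Step 1
Reactants: 1 2-isopropoxyphenol; 2 4-fluorobenzaldehyde
Product: 3 4-(2-isopropoxyphenoxy)benzaldehyde
Conditions: K2CO3, DMF, 120 °C
Reagents that add atoms: none
Why: Nucleophilic aromatic substitution (SNAr), in which the para-formyl group activates the C–F bond toward the phenoxide of 1, is a standard diaryl ether synthesis.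

Step 2
Reactants: 3 4-(2-isopropoxyphenoxy)benzaldehyde
Product: 4 [4-(2-isopropoxyphenoxy)phenyl]methanol
Conditions: NaBH4, MeOH, 0 °C → rt
Reagents that add atoms: none
Why: Borohydride reduction of an aryl aldehyde should give the benzylic alcohol cleanly, the ethers being inert to hydride.

Step 3
Reactants: 4 [4-(2-isopropoxyphenoxy)phenyl]methanol
Product: 6 [4-(2-isopropoxyphenoxy)benzyl]triphenylphosphonium bromide, via benzyl bromide 5 (not isolated)
Conditions: PPh3·HBr, MeCN, reflux
Reagents that add atoms: triphenylphosphine hydrobromide, [Br-].c1ccc(cc1)[PH+](c1ccccc1)c1ccccc1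
Why: The HBr of the salt should convert the electron-rich benzylic alcohol into bromide 5, which triphenylphosphine quaternises by SN2 displacement; aryl isopropyl ethers tolerate this weakly acidic medium.

Step 4
Reactants: 7 methyl 2-(3-hydroxyphenyl)acetate; 8 2-fluoro-3-methoxybenzaldehyde
Product: 9 methyl 2-[3-(2-formyl-6-methoxyphenoxy)phenyl]acetate
Conditions: K2CO3, DMF, 110 °C
Reagents that add atoms: none
Why: SNAr displacement of the fluoride ortho to the formyl group by the phenoxide of 7 should proceed while the mild carbonate base keeps enolate chemistry of the arylacetate ester to a minimum.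

Step 5
Reactants: 6 [4-(2-isopropoxyphenoxy)benzyl]triphenylphosphonium bromide; 9 methyl 2-[3-(2-formyl-6-methoxyphenoxy)phenyl]acetate
Product: 11 methyl 2-[3-(2-{2-[4-(2-isopropoxyphenoxy)phenyl]ethenyl}-6-methoxyphenoxy)phenyl]acetate (E/Z mixture), via phosphonium ylide 10 (not isolated)
Conditions: K2CO3, 18-crown-6 (cat.), CH2Cl2, reflux
Reagents that add atoms: none
Why: Wittig olefination, in which carbonate and crown ether generate the semi-stabilised benzylic ylide 10 that condenses with aldehyde 9 without touching the methyl ester; the alkene geometry is irrelevant because the double bond is saturated next.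

Step 6
Reactants: 11 stilbene ester (E/Z mixture)
Product: 12 methyl 2-[3-(2-{2-[4-(2-isopropoxyphenoxy)phenyl]ethyl}-6-methoxyphenoxy)phenyl]acetate
Conditions: H2 (1 atm), Pd/C (10% Pd on carbon), EtOAc, rt
Reagents that add atoms: none
Why: Heterogeneous catalytic hydrogenation should saturate the stilbene double bond of both isomers, since the molecule holds no benzyl ether, halide or other hydrogenolysable group.

Step 7
Reactants: 12 bibenzyl methyl ester
Product: 13 2-[3-(2-{2-[4-(2-isopropoxyphenoxy)phenyl]ethyl}-6-methoxyphenoxy)phenyl]acetic acid (seco acid)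
Conditions: LiOH·H2O, THF/MeOH/H2O, rt; then 1 M HCl
Reagents that add atoms: water, O (delivered as hydroxide from LiOH, [Li+].[OH-])
Why: Saponification of the methyl ester followed by acidification should give the free arylacetic acid, no other hydrolysable group being present.

Step 8
Reactants: 13 seco arylacetic acid
Product: 15 macrocyclic benzyl aryl ketone (18-membered; carbonyl on the bridge carbon bonded to C1 of ring C; isopropyl ether at C4), via mixed trifluoroacetic anhydride 14 (not isolated)
Conditions: (CF3CO)2O (excess), 85% H3PO4, MeCN, rt; 13 added by syringe pump over about 12 h, final concentration about 1 mM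
Reagents that add atoms: none
Why: Trifluoroacetic anhydride converts the acid into mixed anhydride 14, which under H3PO4 catalysis acts as an acylium-type electrophile; attack by C1 of ring C gives a Wheland intermediate whose deprotonation delivers the aryl ketone, and this ketone deactivates ring C against a second acylation. The closest known chemistry is the Friedel–Crafts acylation of alkoxyarenes with free carboxylic acids under trifluoroacetic anhydride/phosphoric acid activation, together with high-dilution Friedel–Crafts closures of macrocyclic aryl ketones. The 18-membered ring closes by end-to-end electrophilic aromatic substitution that bridges C1 and C5 of ring C in a meta fashion; slow addition keeps the stationary concentration of 14 low so that cyclisation should outrun chain growth, and the two diaryl ether hinges limit the entropic cost. No stereocentre is created. C1 must win over C2, C3, C6 and the other rings: C1 is para to the isopropoxy oxygen, a markedly stronger donor than the diaryl ether oxygen that activates C2 (attack there would give a 19-membered para-bridged isomer), the isopropyl group screens C3, C6 is only ortho to the weaker donor, ring A (comparably electron-rich) can be reached only through strained nine- or ten-membered rings, and rings B and D are far less activated. Aryl isopropyl and methyl ethers should be stable to this medium at room temperature.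

Step 9
Reactants: 15 macrocyclic ketone
Product: 17 macrocyclic bis(bibenzyl) isopropyl ether (target skeleton with isopropoxy at C4 of ring C), via macrocyclic carbinol 16 (not isolated)
Conditions: Et3SiH (excess), CF3CO2H/CH2Cl2, rt
Reagents that add atoms: none
Why: Ionic hydrogenation, in which protonation and hydride transfer give carbinol 16, whose ionisation to a para-isopropoxybenzylic cation and a second hydride transfer from the silane leave the methylene group; the aryl ethers are stable to trifluoroacetic acid at room temperature.

Step 10
Reactants: 17 macrocyclic isopropyl ether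
Product: 19 target CNP0309263.0 (ring C phenol with ring A methyl ether), via aryl dichloroborinate 18 (not isolated)
Conditions: BCl3 (1 M in CH2Cl2), CH2Cl2, −78 → 0 °C; then MeOH/H2O
Reagents that add atoms: none
Why: Lewis-acid ether dealkylation, in which BCl3 coordinates the ether oxygen and the secondary isopropyl group departs as 2-chloropropane far faster than a methyl group, giving borinate 18 that hydrolyses on work-up; the methyl ether and both diaryl ethers should survive at low temperature.

Compound list
1 | 2-isopropoxyphenol | CC(C)Oc1ccccc1O | starting material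
2 | 4-fluorobenzaldehyde | O=Cc1ccc(F)cc1 | starting material
3 | 4-(2-isopropoxyphenoxy)benzaldehyde | CC(C)Oc1ccccc1Oc1ccc(C=O)cc1 | intermediate
4 | [4-(2-isopropoxyphenoxy)phenyl]methanol | CC(C)Oc1ccccc1Oc1ccc(CO)cc1 | intermediate
5 | 1-(bromomethyl)-4-(2-isopropoxyphenoxy)benzene (not isolated) | CC(C)Oc1ccccc1Oc1ccc(CBr)cc1 | intermediate
6 | [4-(2-isopropoxyphenoxy)benzyl]triphenylphosphonium bromide | [Br-].CC(C)Oc1ccccc1Oc1ccc(C[P+](c2ccccc2)(c2ccccc2)c2ccccc2)cc1 | intermediate
7 | methyl 2-(3-hydroxyphenyl)acetate | COC(=O)Cc1cccc(O)c1 | starting material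
8 | 2-fluoro-3-methoxybenzaldehyde | COc1cccc(C=O)c1F | starting material
9 | methyl 2-[3-(2-formyl-6-methoxyphenoxy)phenyl]acetate | COC(=O)Cc1cccc(Oc2c(OC)cccc2C=O)c1 | intermediate
10 | [4-(2-isopropoxyphenoxy)benzylidene]triphenylphosphorane (not isolated) | CC(C)Oc1ccccc1Oc1ccc(C=P(c2ccccc2)(c2ccccc2)c2ccccc2)cc1 | intermediate
11 | methyl 2-[3-(2-{2-[4-(2-isopropoxyphenoxy)phenyl]ethenyl}-6-methoxyphenoxy)phenyl]acetate, E/Z mixture (geometry not specified) | COC(=O)Cc1cccc(Oc2c(OC)cccc2C=Cc2ccc(Oc3ccccc3OC(C)C)cc2)c1 | intermediate
12 | methyl 2-[3-(2-{2-[4-(2-isopropoxyphenoxy)phenyl]ethyl}-6-methoxyphenoxy)phenyl]acetate | COC(=O)Cc1cccc(Oc2c(OC)cccc2CCc2ccc(Oc3ccccc3OC(C)C)cc2)c1 | intermediate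
13 | 2-[3-(2-{2-[4-(2-isopropoxyphenoxy)phenyl]ethyl}-6-methoxyphenoxy)phenyl]acetic acid (key-step precursor) | OC(=O)Cc1cccc(c1)Oc1c(OC)cccc1CCc1ccc(cc1)Oc1ccccc1OC(C)C | intermediate
14 | mixed anhydride of 13 with trifluoroacetic acid (not isolated) | FC(F)(F)C(=O)OC(=O)Cc1cccc(c1)Oc1c(OC)cccc1CCc1ccc(cc1)Oc1ccccc1OC(C)C | intermediate
15 | macrocyclic benzyl aryl ketone, isopropyl ether (key-step product) | COc1cccc2c1Oc1cccc(c1)CC(=O)c1ccc(OC(C)C)c(c1)Oc1ccc(cc1)CC2 | intermediate
16 | macrocyclic benzylic carbinol, racemic (not isolated) | COc1cccc2c1Oc1cccc(c1)CC(O)c1ccc(OC(C)C)c(c1)Oc1ccc(cc1)CC2 | intermediate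
17 | macrocyclic bis(bibenzyl) isopropyl ether | COc1cccc2c1Oc1cccc(c1)CCc1ccc(OC(C)C)c(c1)Oc1ccc(cc1)CC2 | intermediate
18 | aryl dichloroborinate of the target phenol (not isolated) | COc1cccc2c1Oc1cccc(c1)CCc1ccc(OB(Cl)Cl)c(c1)Oc1ccc(cc1)CC2 | intermediate
19 | CNP0309263.0, macrocyclic bis(bibenzyl) phenol | COc1cccc2c1Oc1cccc(c1)CCc1ccc(O)c(c1)Oc1ccc(cc1)CC2 | target

Total step count: 10. Longest linear sequence: 9 steps (steps 1, 2, 3, 5, 6, 7, 8, 9, 10, from 1 and 2).

Steps most likely to fail

Step 8. Chain growth by intermolecular acylation may outrun ring closure, or attack may occur para to the diaryl ether oxygen (C2) and give the 19-membered isomer. The fallback forms the same C1–acyl bond intermolecularly and closes the ring by a Wittig reaction at the bridge between rings D and A. It sets out from 9 and 6. Ester 9 would be saponified (LiOH, THF/H2O, rt; then HCl) to 2-[3-(2-formyl-6-methoxyphenoxy)phenyl]acetic acid F1. Ring C of phosphonium salt 6 would then be acylated with F1 ((CF3CO)2O, H3PO4, MeCN, rt); ring A of F1 is deactivated by its formyl group and ring D of 6 by the phosphoniomethyl group, so the keto aldehyde phosphonium bromide F2 should result. Intramolecular Wittig olefination under high dilution (K2CO3, 18-crown-6, CH2Cl2, reflux, slow addition) should give the macrocyclic stilbene ketone F3. Hydrogenation (H2, Pd/C, EtOAc) returns to the route at 15.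

Step 4. At the temperature that the flanked fluoride needs, the acidic arylacetate methylene may condense with the aldehyde, or the ester may be cleaved. The fallback carries the ring B side chain as a primary alcohol and sets out from 8. SNAr with commercial 2-(3-hydroxyphenyl)ethanol (OCCc1cccc(O)c1; K2CO3, DMF, 110 °C) should give 2-[3-(2-hydroxyethyl)phenoxy]-3-methoxybenzaldehyde F4. Wittig coupling with 6 (K2CO3, 18-crown-6, CH2Cl2, reflux) should give the stilbene alcohol F5, and hydrogenation (H2, Pd/C, EtOAc) the bibenzyl alcohol F6. Oxidation of the primary alcohol (TEMPO cat., PhI(OAc)2, MeCN/H2O, rt) returns to the route at 13.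

Step 9. The benzylic cation may be captured by a neighbouring electron-rich ring across the macrocycle before hydride arrives, or the isopropyl group may be lost in the acid. The fallback is a cation-free Wolff–Kishner reduction (Huang-Minlon procedure) and sets out from 15. Condensation with N2H4·H2O in diethylene glycol at 130 °C should give the macrocyclic hydrazone F7. Heating with KOH at 190–200 °C expels dinitrogen and returns to the route at 17.

Further compounds
F1 | step 8 | 2-[3-(2-formyl-6-methoxyphenoxy)phenyl]acetic acid | OC(=O)Cc1cccc(Oc2c(OC)cccc2C=O)c1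
F2 | step 8 | keto aldehyde phosphonium bromide (ring C acylated at C1 by F1) | [Br-].COc1cccc(C=O)c1Oc1cccc(CC(=O)c2ccc(OC(C)C)c(Oc3ccc(C[P+](c4ccccc4)(c4ccccc4)c4ccccc4)cc3)c2)c1
F3 | step 8 | macrocyclic stilbene ketone, E/Z mixture (geometry not specified) | COc1cccc2c1Oc1cccc(c1)CC(=O)c1ccc(OC(C)C)c(c1)Oc1ccc(cc1)C=C2
F4 | step 4 | 2-[3-(2-hydroxyethyl)phenoxy]-3-methoxybenzaldehyde | OCCc1cccc(Oc2c(OC)cccc2C=O)c1
F5 | step 4 | 2-[3-(2-{2-[4-(2-isopropoxyphenoxy)phenyl]ethenyl}-6-methoxyphenoxy)phenyl]ethanol, E/Z mixture (geometry not specified) | OCCc1cccc(Oc2c(OC)cccc2C=Cc2ccc(Oc3ccccc3OC(C)C)cc2)c1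
F6 | step 4 | 2-[3-(2-{2-[4-(2-isopropoxyphenoxy)phenyl]ethyl}-6-methoxyphenoxy)phenyl]ethanol | OCCc1cccc(Oc2c(OC)cccc2CCc2ccc(Oc3ccccc3OC(C)C)cc2)c1
F7 | step 9 | hydrazone of macrocyclic ketone 15 | COc1cccc2c1Oc1cccc(c1)CC(=NN)c1ccc(OC(C)C)c(c1)Oc1ccc(cc1)CC2
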